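All constants are made up; what happens was integrated by code.

Over 25 min you have three flasks in which the starting complex condenses with itself, and the amount that the incoming ligand diverts is what you need to reckon.

    starting complex + incoming ligand → leaving ligand + complex with one exchanged (k1 = 0.00911 /M/s)
    complex with one exchanged + incoming ligand → leaving ligand + complex with two exchanged (k2 = 0.00173 /M/s)
    complex with two exchanged + incoming ligand → leaving ligand + complex with three exchanged (k3 = 0.00521 /M/s)
    incoming ligand → decomposed reagent (k4 = 0.0120 /s)
    2 starting complex → self-condensation product (k5 = 0.00254 /M/s)
the same everywhere: time 25 min
- green: starting complex 0.40 M; incoming ligand 0.240 M (fed, over 15 min); all else is in the flask from the start; the feed brings no volume worth counting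
- ochre: starting complex 0.40 M (fed, over 15 min); incoming ligand 0.240 M; all else is in the flask from the start; the feed brings no volume worth counting
- grey: starting complex 0.40 M; incoming ligand 0.240 M; everything together at the start
- which flask leads in amount of self-condensation product, in percent of the starting complex charged ("all alike" within 1.5 percentage points) (green / ochre / grey / all alike)
- how much self-condensation product is there at the end, in percent of the starting complex charged: green
- how much self-condensation product is there at the end, in percent of the starting complex charged: ochre
- how much self-condensation product is there at the end, in percent of the starting complex charged: grey
- percentages count the starting complex that a species holds: one self-condensation product counts as two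
- for a step with 2 of a species take k times the square, and two of it per event
- run time (green): 25 min

- The incoming ligand forks, decaying pseudo-first-order at fixed c(starting complex): 23.3% exchanges at the charged c(starting complex). Call this selectivity, the exchange constant times c(starting complex) over that product plus the decomposition constant, the capture share.
- In grey the ligand lives 63.9 s at the charged c(starting complex), and I reckon that exchange and condensation over that time put the midpoint c(starting complex) at 0.346 M. Going round once more gives a capture share of 20.8%, so 0.0499 M exchanges.
- Condensing the remainder over the run, I expect 63.7% as product in grey.
- Green's feed lasts 14 ligand lifetimes, and reckoning with condensation by itself I put its mean c(starting complex) during the feed at 0.227 M. Its capture share is therefore 14.7%, so 0.0353 M exchanges and I expect 67.0% as product in green. I leave ochre unreckoned.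
- If product is what you want, leave green's feed alone, because its reckoned capture share is lower than grey's.
- The forecast names green, with 68.4% for green, 62.6% for ochre and 63.1% for grey, on the ground that “slow feeding into the full charge of complex sends most of it to decomposition”. Its green stands above mine and its grey below mine.
- The flasks give 69.5% for green, 62.5% for ochre and 64.2% for grey, so green leads. Grey holds 0.0492 M of leaving ligand at the end, close to the 0.0499 M reckoned. In ochre, I reckon the complex fed over 83.3 s, the ligand's lifetime against decomposition, at 0.0370 M, which makes the capture share 2.73% and the exchange 0.00656 M. Ochre holds 0.00592 M of leaving ligand at the end.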